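**Strategy**

The seven-membered ring is closed at the bond between C10 (the acetoxy carbon) and C1 (the methyl-bearing ring-fusion carbon). A 2-cyclopentenyl-4-methyl-3,6-dihydro-2H-pyran, assembled from (S)-terpinen-4-ol, is lithiated at its allylic OCH2 (C10) and should undergo a ring-enlarging [2,3]-Wittig shift: the ring ether oxygen, attached to C6, leaves as C10 attacks C1. One operation forms C10–C1, the quaternary centre, the C10 carbinol anti to the angular methyl, and both ring alkenes (C8=C9, C5=C6). It exploits the fact that C10 and C6, 1,4 across the seven-membered ring, are both oxygenated, so one oxygen can bridge them. Epoxidation and a C10–O silicon tether then set the remaining centres.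

Key step: step 7

Remark on numbering: daucane numbering of the target is used for all intermediates (C1 ring-fusion carbon bearing CH3; C2, C3 ring CH2; C4 carbinol carbon bearing isopropyl; C5 ring-fusion CH; C6 carbon bearing the 3-methylbutanoate; C7 CH2; C8, C9 epoxide carbons, C8 bearing CH3; C10 acetoxy carbon; β is the face of the C1 methyl).

Remark on the starting material: (S)-(+)-terpinen-4-ol is assumed to be used in enantiomerically pure form (commercial material, enriched if necessary).

**Route**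

Step 1
Reactants: 1 (S)-(+)-terpinen-4-ol; 2 triethylsilyl trifluoromethanesulfonate
Product: 3 triethyl{[(1S)-4-methyl-1-(propan-2-yl)cyclohex-3-en-1-yl]oxy}silane
Conditions: TESOTf, 2,6-lutidine, CH2Cl2, 0 °C
Reagents that add atoms: triethylsilyl trifluoromethanesulfonate (CC[Si](CC)(CC)OS(=O)(=O)C(F)(F)F)
Why: Silyl ether protection of the hindered tertiary alcohol with the silyl triflate should proceed cleanly and masks the hydroxyl against hemiketal formation, retro-aldol cleavage and O-alkylation later, the stereocentre being untouched.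

Step 2
Reactants: 3 silyl ether; 4 ozone
Product: 6 (3S)-6-oxo-3-(propan-2-yl)-3-(triethylsilyloxy)heptanal, via secondary ozonide 5 (not isolated)
Conditions: O3, CH2Cl2, −78 °C; then Me2S, −78 °C → rt
Reagents that add atoms: ozone ([O-][O+]=O)
Why: Ozonolysis of the trisubstituted ring alkene with reductive work-up should cleave the cyclohexene to the 1,6-keto aldehyde without touching the silyl ether or the quaternary stereocentre.

Step 3
Reactants: 6 keto aldehyde
Product: 7 (5R)-2-methyl-5-(propan-2-yl)-5-(triethylsilyloxy)cyclopent-1-ene-1-carbaldehyde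
Conditions: piperidine (cat.), AcOH (cat.), benzene, 80 °C, Dean–Stark
Reagents that add atoms: none
Why: Amine/acid-catalysed intramolecular aldol condensation through the aldehyde enamine (five-membered ring closure onto the methyl ketone, then dehydration) should give the tetrasubstituted cyclopentenecarbaldehyde, the quaternary carbinol centre being non-enolisable.

Step 4
Reactants: 7 enal; 8 2-methylallylmagnesium chloride; 9 (−)-B-methoxydiisopinocampheylborane (from (+)-α-pinene)
Product: 11 (1S)-3-methyl-1-[(5R)-2-methyl-5-(propan-2-yl)-5-(triethylsilyloxy)cyclopent-1-en-1-yl]but-3-en-1-ol, via diisopinocampheylborinate ester 10 (not isolated)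
Conditions: (−)-Ipc2BOMe, CH2=C(CH3)CH2MgCl, Et2O, −78 °C → rt; then 7, Et2O, −78 °C; then NaBO3·4H2O, THF/H2O, rt
Reagents that add atoms: 2-methylallylmagnesium chloride (CC(=C)C[Mg]Cl)
Why: Brown asymmetric methallylboration through a chair Zimmerman–Traxler transition state should deliver the methallyl group to the Si face of the aldehyde under control of the isopinocampheyl groups, setting the (S)-carbinol C6 by reagent control.

Step 5
Reactants: 11 homoallylic alcohol; 12 allyl bromide
Product: 13 triethyl({(1R)-3-methyl-2-[(1S)-3-methyl-1-(prop-2-en-1-yloxy)but-3-en-1-yl]-1-(propan-2-yl)cyclopent-2-en-1-yl}oxy)silane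
Conditions: NaH, allyl bromide, Bu4NI (cat.), THF/DMF, 0 °C → rt
Reagents that add atoms: allyl bromide (C=CCBr)
Why: Williamson etherification of the sodium alkoxide with allyl bromide should give the allyl methallyl-carbinyl ether, the tertiary hydroxyl being silylated and no stereocentre being involved.

Step 6
Reactants: 13 allyl ether
Product: 14 (2S)-4-methyl-2-[(5R)-2-methyl-5-(propan-2-yl)-5-(triethylsilyloxy)cyclopent-1-en-1-yl]-3,6-dihydro-2H-pyran
Conditions: second-generation Grubbs catalyst RuCl2(=CHPh)(PCy3)(H2IMes) (cat.), CH2Cl2, 40 °C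
Reagents that add atoms: none
Why: Ring-closing metathesis of the allyl and methallyl groups should give the trisubstituted dihydropyran with loss of ethylene, the tetrasubstituted cyclopentene double bond being inert to the ruthenium carbene.

Step 7
Reactants: 14 dihydropyran
Product: 17 (1S,4R,10R)-4β-(triethylsilyloxy)dauca-5,8-dien-10α-ol, via C10-lithiated dihydropyran 15 (not isolated), via lithium alkoxide 16 (not isolated)
Conditions: s-BuLi, THF, −78 → −30 °C; then aq. NH4Cl
Reagents that add atoms: none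
Why: Proposed new method: s-BuLi should remove a proton from the allylic OCH2 (C10) of 14, and the allyl-stabilised α-alkoxy carbanion then attacks the methyl-bearing alkene carbon C1 of the cyclopentenyl group on the other α-carbon (C6) while the allylic C6–O bond breaks, a concerted [2,3]-Wittig shift whose five-centre array is bridged by C7–C8=C9 into a transition state shaped like an 8-oxabicyclo[3.2.1]octadiene. The closest known reactions are the [2,3]-Wittig ring contraction of cyclic bis-allylic ethers and the ring-enlarging [2,3] shifts of 2-vinyl cyclic onium ylides; what is new is that carbanion and allylic carbon sit in the same six-membered ether, so that the shift enlarges it by one atom. The seven-membered carbocycle closes by intramolecular SN2′-type attack of C10 on C1 (7-endo with respect to the new C5=C6 bond, which the ring forces to be cis). C1 is set by suprafacial 1,3-transfer of chirality from the (S)-configured C6, since only the rotamer with C7 turned towards C1 can close the ring, and C10 is set by the oxygen bridge of the bicyclic transition state, which places the new alkoxide anti to the angular methyl. The step needs lithiation at the secondary allylic OCH2 instead of the hindered tertiary O–CH and [2,3] shift in preference to radical-pair [1,2] or [1,4] migration; low temperature and the pseudo-axial cyclopentenyl group, whose π bond lies over C10 and parallel to the breaking C–O bond, should favour this, and a [1,4] product (a cis-divinylcyclopropane enolate) would reach the same alkoxide by Cope rearrangement.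

Step 8
Reactants: 17 dienol; 18 tert-butyl hydroperoxide
Product: 19 8α,9α-epoxy-4β-(triethylsilyloxy)dauc-5-en-10α-ol
Conditions: VO(acac)2 (cat.), t-BuOOH, CH2Cl2, 0 °C → rt
Reagents that add atoms: tert-butyl hydroperoxide (CC(C)(C)OO)
Why: Vanadium-catalysed hydroxyl-directed epoxidation should deliver oxygen to the allylic C8=C9 bond syn to the C10 hydroxyl (α-epoxide, as known for cyclohept-2-enols) and leave the hindered, only homoallylic C5=C6 bond untouched.

Step 9
Reactants: 19 epoxy alcohol; 20 1,1,3,3-tetramethyldisilazane; 21 hydrogen peroxide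
Product: 24 8α,9α-epoxy-4β-(triethylsilyloxy)-5α-daucane-6α,10α-diol, via 10-O-dimethylsilyl ether 22 (not isolated), via bridged cyclic siloxane 23 (not isolated)
Conditions: (HMe2Si)2NH, 60 °C, then evaporation; Karstedt catalyst Pt2[(CH2=CHSiMe2)2O]3 (cat.), toluene, 60 °C; then 30% H2O2, KF, KHCO3, THF/MeOH, rt
Reagents that add atoms: hydrogen peroxide (OO)
Why: Tamao intramolecular hydrosilylation followed by Tamao–Fleming oxidation should add Si–H syn across C5=C6 from the concave α face to which the C10 oxygen is tied (silicon to the less substituted C6 in the endo mode, hydrogen to C5, since exo closure would place silicon on the fully substituted C5), and oxidation of the C–Si bond with retention then gives the 6α-hydroxyl and the trans ring fusion (5α-H).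

Step 10
Reactants: 24 diol; 25 3-methylbutanoic anhydride
Product: 26 8α,9α-epoxy-10α-hydroxy-4β-(triethylsilyloxy)-5α-daucan-6α-yl 3-methylbutanoate
Conditions: (i-PrCH2CO)2O (1 equiv), DMAP (cat.), Et3N, CH2Cl2, −20 → 0 °C
Reagents that add atoms: 3-methylbutanoic anhydride (CC(C)CC(=O)OC(=O)CC(C)C)
Why: DMAP-catalysed acylation is expected to occur first at the C6 hydroxyl, which has a CH2 neighbour, in preference to the neopentylic C10 hydroxyl flanked by the quaternary C1 and the epoxide, no stereocentre being affected.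

Step 11
Reactants: 26 hydroxy ester; 27 acetic anhydride
Product: 28 10α-acetoxy-8α,9α-epoxy-4β-(triethylsilyloxy)-5α-daucan-6α-yl 3-methylbutanoate
Conditions: Ac2O, DMAP, pyridine, CH2Cl2, rt
Reagents that add atoms: acetic anhydride (CC(=O)OC(C)=O)
Why: Acetylation under nucleophilic catalysis should esterify the remaining hindered secondary C10 hydroxyl, the tertiary alcohol being silylated.

Step 12
Reactants: 28 silyl-protected diester
Product: 29 10α-acetoxy-8α,9α-epoxy-4β-hydroxy-5α-daucan-6α-yl 3-methylbutanoate, (1S,4R,5S,6S,8R,9S,10S), CNP0137153.1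
Conditions: HF·pyridine, pyridine, THF, 0 °C → rt
Reagents that add atoms: none
Why: Fluoride-mediated desilylation under pyridine-buffered conditions should cleave the tertiary triethylsilyl ether while leaving the trisubstituted epoxide and both esters intact.

**Compound list**

1 | (S)-(+)-terpinen-4-ol, (1S)-4-methyl-1-(propan-2-yl)cyclohex-3-en-1-ol | CC1=CC[C@](O)(C(C)C)CC1 | starting material
2 | triethylsilyl trifluoromethanesulfonate | CC[Si](CC)(CC)OS(=O)(=O)C(F)(F)F | starting material
3 | triethyl{[(1S)-4-methyl-1-(propan-2-yl)cyclohex-3-en-1-yl]oxy}silane | CC1=CC[C@](O[Si](CC)(CC)CC)(C(C)C)CC1 | intermediate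
4 | ozone | [O-][O+]=O | starting material
5 | secondary ozonide of 3 (1,2,4-trioxolane across the former alkene carbons, configuration at the two acetal carbons not defined) | CC12CC[C@@](O[Si](CC)(CC)CC)(C(C)C)CC(OO1)O2 | intermediate (not isolated)
6 | (3S)-6-oxo-3-(propan-2-yl)-3-(triethylsilyloxy)heptanal | CC(=O)CC[C@@](O[Si](CC)(CC)CC)(C(C)C)CC=O | intermediate
7 | (5R)-2-methyl-5-(propan-2-yl)-5-(triethylsilyloxy)cyclopent-1-ene-1-carbaldehyde | O=CC1=C(C)CC[C@@]1(O[Si](CC)(CC)CC)C(C)C | intermediate
8 | 2-methylallylmagnesium chloride | CC(=C)C[Mg]Cl | starting material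
9 | (−)-B-methoxydiisopinocampheylborane (from (+)-α-pinene) | COB([C@@H]1C[C@@H]2C[C@H]([C@H]1C)C2(C)C)[C@@H]1C[C@@H]2C[C@H]([C@H]1C)C2(C)C | starting material
10 | diisopinocampheylborinate ester of 11 | CC(=C)C[C@H](OB([C@@H]1C[C@@H]2C[C@H]([C@H]1C)C2(C)C)[C@@H]1C[C@@H]2C[C@H]([C@H]1C)C2(C)C)C1=C(C)CC[C@@]1(O[Si](CC)(CC)CC)C(C)C | intermediate (not isolated)
11 | (1S)-3-methyl-1-[(5R)-2-methyl-5-(propan-2-yl)-5-(triethylsilyloxy)cyclopent-1-en-1-yl]but-3-en-1-ol | CC(=C)C[C@H](O)C1=C(C)CC[C@@]1(O[Si](CC)(CC)CC)C(C)C | intermediate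
12 | allyl bromide | C=CCBr | starting material
13 | allyl ether of 11, triethyl({(1R)-3-methyl-2-[(1S)-3-methyl-1-(prop-2-en-1-yloxy)but-3-en-1-yl]-1-(propan-2-yl)cyclopent-2-en-1-yl}oxy)silane | C=CCO[C@@H](CC(C)=C)C1=C(C)CC[C@@]1(O[Si](CC)(CC)CC)C(C)C | intermediate
14 | (2S)-4-methyl-2-[(5R)-2-methyl-5-(propan-2-yl)-5-(triethylsilyloxy)cyclopent-1-en-1-yl]-3,6-dihydro-2H-pyran | CC1=CCO[C@@H](C1)C1=C(C)CC[C@@]1(O[Si](CC)(CC)CC)C(C)C | intermediate
15 | 14 lithiated at the allylic OCH2 carbon (C10) | CC1=C[CH]([Li])O[C@@H](C1)C1=C(C)CC[C@@]1(O[Si](CC)(CC)CC)C(C)C | intermediate (not isolated)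
16 | lithium alkoxide of 17 | [Li]O[C@@H]1C=C(C)CC=C2[C@]1(C)CC[C@@]2(O[Si](CC)(CC)CC)C(C)C | intermediate (not isolated)
17 | (1S,4R,10R)-4β-(triethylsilyloxy)dauca-5,8-dien-10α-ol (C1 methyl β) | O[C@@H]1C=C(C)CC=C2[C@]1(C)CC[C@@]2(O[Si](CC)(CC)CC)C(C)C | intermediate
18 | tert-butyl hydroperoxide | CC(C)(C)OO | starting material
19 | 8α,9α-epoxy-4β-(triethylsilyloxy)dauc-5-en-10α-ol | O[C@@H]1[C@@H]2O[C@]2(C)CC=C2[C@]1(C)CC[C@@]2(O[Si](CC)(CC)CC)C(C)C | intermediate
20 | 1,1,3,3-tetramethyldisilazane | C[SiH](C)N[SiH](C)C | starting material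
21 | hydrogen peroxide | OO | starting material
22 | 10-O-dimethylsilyl (Si–H) ether of 19 | C[SiH](C)O[C@@H]1[C@@H]2O[C@]2(C)CC=C2[C@]1(C)CC[C@@]2(O[Si](CC)(CC)CC)C(C)C | intermediate (not isolated)
23 | cyclic siloxane with an O–SiMe2 bridge from C10–O to C6 on the α face, 5α-H | C[Si]1(C)O[C@@H]2[C@@H]3O[C@]3(C)C[C@H]1[C@@H]1[C@]2(C)CC[C@@]1(O[Si](CC)(CC)CC)C(C)C | intermediate (not isolated)
24 | 8α,9α-epoxy-4β-(triethylsilyloxy)-5α-daucane-6α,10α-diol | O[C@@H]1[C@@H]2O[C@]2(C)C[C@H](O)[C@@H]2[C@]1(C)CC[C@@]2(O[Si](CC)(CC)CC)C(C)C | intermediate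
25 | 3-methylbutanoic (isovaleric) anhydride | CC(C)CC(=O)OC(=O)CC(C)C | starting material
26 | 8α,9α-epoxy-10α-hydroxy-4β-(triethylsilyloxy)-5α-daucan-6α-yl 3-methylbutanoate | O[C@@H]1[C@@H]2O[C@]2(C)C[C@H](OC(=O)CC(C)C)[C@@H]2[C@]1(C)CC[C@@]2(O[Si](CC)(CC)CC)C(C)C | intermediate
27 | acetic anhydride | CC(=O)OC(C)=O | starting material
28 | 10α-acetoxy-8α,9α-epoxy-4β-(triethylsilyloxy)-5α-daucan-6α-yl 3-methylbutanoate | CC(=O)O[C@@H]1[C@@H]2O[C@]2(C)C[C@H](OC(=O)CC(C)C)[C@@H]2[C@]1(C)CC[C@@]2(O[Si](CC)(CC)CC)C(C)C | intermediate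
29 | 10α-acetoxy-8α,9α-epoxy-4β-hydroxy-5α-daucan-6α-yl 3-methylbutanoate, (1S,4R,5S,6S,8R,9S,10S), CNP0137153.1 | CC(=O)O[C@@H]1[C@@H]2O[C@]2(C)C[C@H](OC(=O)CC(C)C)[C@@H]2[C@]1(C)CC[C@@]2(O)C(C)C | target

**Step count and risks**

Total step count: 12. Longest linear sequence: 12 steps (from 1).

Steps most likely to fail:

1. Step 7 (Proposed new method). The lithiated ether may instead break its C6–O bond to a radical pair and recombine by [1,2] or [1,4] migration (ring contraction). It may also be lithiated at the tertiary O–CH, or open by elimination after deprotonation at C7. Fallback with known chemistry, from enal 7 back to dienol 17, making the same C10–C1 bond by a divinylcyclopropane–cycloheptadiene (Cope) rearrangement. Still–Gennari olefination of 7 with methyl 2-[bis(2,2,2-trifluoroethoxy)phosphoryl]propanoate (KHMDS, 18-crown-6, THF, −78 °C) should give methyl (2Z)-dienoate F1. Reduction with i-Bu2AlH (CH2Cl2, −78 °C) gives (2Z)-dienol F2. Hydroxyl-directed Charette cyclopropanation of the proximal alkene (Zn(CH2I)2·DME, the tartramide-derived butyldioxaborolane enantiomer that leads to the (1S,2R) product, CH2Cl2, 0 °C) gives cis-cyclopropylmethanol F3. Dess–Martin periodinane gives cyclopropanecarbaldehyde F4, used at once. Wittig reaction with the ylide from [(4-methoxybenzyloxy)methyl]triphenylphosphonium chloride (NaHMDS, THF, −78 → 0 °C) gives 4-methoxybenzyl enol ether F5. On warming in toluene (60–80 °C) its (E)-isomer, a cis-1,2-dialkenylcyclopropane, should rearrange through the boat transition state to PMB-protected dienol F6; the E-oxygen ends anti to the angular methyl, and the slower (Z)-isomer is removed. DDQ (CH2Cl2, pH 7 buffer) then returns 17.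

2. Step 9. The platinum hydride may fail to insert the hindered trisubstituted C5=C6 bond, or the ring may close in the exo sense (silicon on C5). Fallback from epoxy alcohol 19 back to diol 24, replacing the silicon tether by a phosphorus-directed catalytic hydroboration. ClPPh2 (Et3N, DMAP, THF) gives C10 O-diphenylphosphinite F7. Rhodium-catalysed hydroboration with catecholborane ([Rh(nbd)(dppb)]BF4, THF), directed by the bound phosphorus, should add hydrogen to C5 and boron to C6 from the α face to give catechol boronate F8. Methanolysis of the phosphinite and oxidation (MeOH; then H2O2, NaOH, 0 °C) return 24.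

3. Step 10. The two hindered secondary hydroxyls may be acylated at similar rates, or in the reverse order. Fallback from cyclic siloxane 23 (isolated after the hydrosilylation stage of step 9) back to diester 28, unmasking the two oxygens one after the other. HF·pyridine (pyridine, THF, 0 °C) cleaves the Si–O bond to fluorosilyl alcohol F9. Ac2O/DMAP/pyridine gives fluorosilyl acetate F10. Tamao–Fleming oxidation (H2O2, KF, KHCO3, THF/MeOH) gives 10-acetoxy 6-alcohol F11. Acylation with 3-methylbutanoic anhydride (DMAP, Et3N) returns 28.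

Further compounds
F1 | step 7 | methyl (2Z)-2-methyl-3-[(5R)-2-methyl-5-(propan-2-yl)-5-(triethylsilyloxy)cyclopent-1-en-1-yl]prop-2-enoate | COC(=O)/C(C)=C\C1=C(C)CC[C@@]1(O[Si](CC)(CC)CC)C(C)C
F2 | step 7 | (2Z)-2-methyl-3-[(5R)-2-methyl-5-(propan-2-yl)-5-(triethylsilyloxy)cyclopent-1-en-1-yl]prop-2-en-1-ol | OC/C(C)=C\C1=C(C)CC[C@@]1(O[Si](CC)(CC)CC)C(C)C
F3 | step 7 | {(1S,2R)-1-methyl-2-[(5R)-2-methyl-5-(propan-2-yl)-5-(triethylsilyloxy)cyclopent-1-en-1-yl]cyclopropyl}methanol (CH2OH and cyclopentenyl cis) | OC[C@@]1(C)C[C@H]1C1=C(C)CC[C@@]1(O[Si](CC)(CC)CC)C(C)C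
F4 | step 7 | (1S,2S)-1-methyl-2-[(5R)-2-methyl-5-(propan-2-yl)-5-(triethylsilyloxy)cyclopent-1-en-1-yl]cyclopropane-1-carbaldehyde (CHO and cyclopentenyl cis) | O=C[C@@]1(C)C[C@H]1C1=C(C)CC[C@@]1(O[Si](CC)(CC)CC)C(C)C
F5 | step 7 | (E)-4-methoxybenzyl enol ether of F4, cis-1-(2-alkoxyethenyl)-2-cyclopentenyl-1-methylcyclopropane | COc1ccc(CO/C=C/[C@@]2(C)C[C@H]2C2=C(C)CC[C@@]2(O[Si](CC)(CC)CC)C(C)C)cc1
F6 | step 7 | 10-O-(4-methoxybenzyl) ether of 17 | COc1ccc(CO[C@@H]2C=C(C)CC=C3[C@]2(C)CC[C@@]3(O[Si](CC)(CC)CC)C(C)C)cc1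
F7 | step 9 | 10-O-diphenylphosphinite of 19 | c1ccc(cc1)P(O[C@@H]1[C@@H]2O[C@]2(C)CC=C2[C@]1(C)CC[C@@]2(O[Si](CC)(CC)CC)C(C)C)c1ccccc1
F8 | step 9 | 6α-(1,3,2-benzodioxaborol-2-yl) 5α-H adduct of F7 | c1ccc(cc1)P(O[C@@H]1[C@@H]2O[C@]2(C)C[C@H](B2Oc3ccccc3O2)[C@@H]2[C@]1(C)CC[C@@]2(O[Si](CC)(CC)CC)C(C)C)c1ccccc1
F9 | step 10 | 8α,9α-epoxy-6α-(fluorodimethylsilyl)-4β-(triethylsilyloxy)-5α-daucan-10α-ol | O[C@@H]1[C@@H]2O[C@]2(C)C[C@H]([Si](C)(C)F)[C@@H]2[C@]1(C)CC[C@@]2(O[Si](CC)(CC)CC)C(C)C
F10 | step 10 | 8α,9α-epoxy-6α-(fluorodimethylsilyl)-4β-(triethylsilyloxy)-5α-daucan-10α-yl acetate | CC(=O)O[C@@H]1[C@@H]2O[C@]2(C)C[C@H]([Si](C)(C)F)[C@@H]2[C@]1(C)CC[C@@]2(O[Si](CC)(CC)CC)C(C)C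
F11 | step 10 | 8α,9α-epoxy-6α-hydroxy-4β-(triethylsilyloxy)-5α-daucan-10α-yl acetate | CC(=O)O[C@@H]1[C@@H]2O[C@]2(C)C[C@H](O)[C@@H]2[C@]1(C)CC[C@@]2(O[Si](CC)(CC)CC)C(C)C
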